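**Plan**
- Retrosynthesis: the three phenols are unmasked last (MOM ethers); the C3–H stereocentre is traced back to a C3 allyl ester, removed by enantioselective decarboxylative protonation.
- The pyranone ring C is then opened at C2–C3 and O1–C8a, which leaves formaldehyde and an α-aryl β-ketoester with fluorine on ring A ortho to the ketone.
- Enabling feature: C3 (flanked by the C4 ketone, the ester and ring B) is a soft carbon nucleophile placed 1,4 to C8a, whose C–F bond is activated by the same C4 carbonyl; this pair takes up the C and the O of CH2=O.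
- The ketoester is cut at C3–C4 (aldol, then oxidation) into a ring-A aldehyde (from 5-fluororesorcinol) and a ring-B allyl arylacetate (from 2,4-dihydroxyphenylacetic acid).
- Forward order: dimethylpyran ring on ring B (lactone differentiation, propargyl ether Claisen), C3–C4 union, ring C closure, stereocentre, deprotection.
- Stereochemistry: the only stereocentre, C3 (R), is set in step 11 by the chiral ligand; the quaternary centre made in the key step is racemic and is erased there.

Key step: step 10

Assumption: the (S)-configured ligand with Meldrum's acid is taken, by analogy with other 3-aryl chromanone allyl esters, to protonate the enolate face that gives (3R); if the sense proves opposite, the mirror-image ligand is used and nothing else changes.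

**Step 1**
Reactants: 1 5-fluororesorcinol (5-fluorobenzene-1,3-diol)
Product: 3 2-fluoro-4,6-dihydroxybenzaldehyde, via iminium salt 2 (not isolated)
Conditions: POCl3, DMF, MeCN, 0 °C → rt; then H2O, 50 °C
Reagents that add atoms: N,N-dimethylformamide CN(C)C=O; water O
Why: Vilsmeier–Haack formylation should occur para to one hydroxyl and ortho to the other (the position flanked by F and OH), as with resorcinol, and hydrolysis of the iminium salt then gives the aldehyde.

**Step 2**
Reactants: 3 2-fluoro-4,6-dihydroxybenzaldehyde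
Product: 4 2-fluoro-4,6-bis(methoxymethoxy)benzaldehyde
Conditions: NaH, MOMCl, DMF, 0 °C → rt
Reagents that add atoms: chloromethyl methyl ether COCCl
Why: O-alkylation of both sodium phenoxides (Williamson type) should protect also the hydrogen-bonded 6-OH as its acetal.

**Step 3**
Reactants: 5 2,4-dihydroxyphenylacetic acid
Product: 6 6-hydroxybenzofuran-2(3H)-one
Conditions: TsOH·H2O (cat.), toluene, reflux, Dean–Stark
Reagents that add atoms: none
Why: Acid-catalysed lactonisation can involve only the 2-OH (five-membered ring), which differentiates the two phenols.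

**Step 4**
Reactants: 6 6-hydroxybenzofuran-2(3H)-one
Product: 7 6-(methoxymethoxy)benzofuran-2(3H)-one
Conditions: MOMCl, iPr2NEt, CH2Cl2, 0 °C
Reagents that add atoms: chloromethyl methyl ether COCCl
Why: Phenol O-alkylation with a hindered amine base, which is too weak to enolise the lactone appreciably, should protect the remaining phenol.

**Step 5**
Reactants: 7 6-(methoxymethoxy)benzofuran-2(3H)-one
Product: 8 allyl 2-[2-hydroxy-4-(methoxymethoxy)phenyl]acetate
Conditions: allyl alcohol (solvent), K2CO3 (cat.), rt; AcOH quench, concentration below 30 °C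
Reagents that add atoms: allyl alcohol C=CCO
Why: Base-catalysed alcoholysis (transesterification) of the activated aryl-ester lactone in neat alcohol should release the phenol that becomes the pyran oxygen and install the allyl ester.

**Step 6**
Reactants: 8 allyl 2-[2-hydroxy-4-(methoxymethoxy)phenyl]acetate
Product: 9 allyl 2-[4-(methoxymethoxy)-2-[(2-methylbut-3-yn-2-yl)oxy]phenyl]acetate
Conditions: 3-chloro-3-methylbut-1-yne, DBU, CuCl2·2H2O (cat.), MeCN, 0 °C
Reagents that add atoms: 3-chloro-3-methylbut-1-yne CC(C)(Cl)C#C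
Why: Copper-catalysed propargylic etherification of phenols with tertiary propargyl chlorides runs at 0 °C, cold enough to keep the ortho ester from relactonising.

**Step 7**
Reactants: 9 allyl 2-[4-(methoxymethoxy)-2-[(2-methylbut-3-yn-2-yl)oxy]phenyl]acetate
Product: 11 allyl 2-[5-(methoxymethoxy)-2,2-dimethyl-2H-chromen-8-yl]acetate, via allenyl phenol 10 (not isolated)
Conditions: N,N-diethylaniline, 160 °C
Reagents that add atoms: none
Why: Aryl propargyl ether Claisen rearrangement to the only free ortho position (between the two oxygens), then 1,5-hydrogen shift and oxa-6π electrocyclisation, should give the 2,2-dimethylchromene with unambiguous regiochemistry.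

**Step 8**
Reactants: 11 allyl 2-[5-(methoxymethoxy)-2,2-dimethyl-2H-chromen-8-yl]acetate; 4 2-fluoro-4,6-bis(methoxymethoxy)benzaldehyde
Product: 13 allyl 3-[2-fluoro-4,6-bis(methoxymethoxy)phenyl]-3-hydroxy-2-[5-(methoxymethoxy)-2,2-dimethyl-2H-chromen-8-yl]propanoate (diastereomer mixture), via lithium enolate 12 (not isolated)
Conditions: LiN(SiMe3)2, THF, −78 °C; then 4; AcOH, −78 °C
Reagents that add atoms: none
Why: Aldol addition of the ester lithium enolate to the non-enolisable aldehyde joins C3 to C4, and both new stereocentres are irrelevant because they are erased in steps 9 and 11.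

**Step 9**
Reactants: 13 allyl 3-[2-fluoro-4,6-bis(methoxymethoxy)phenyl]-3-hydroxy-2-[5-(methoxymethoxy)-2,2-dimethyl-2H-chromen-8-yl]propanoate
Product: 14 allyl 3-[2-fluoro-4,6-bis(methoxymethoxy)phenyl]-2-[5-(methoxymethoxy)-2,2-dimethyl-2H-chromen-8-yl]-3-oxopropanoate (racemic, keto/enol mixture)
Conditions: Dess–Martin periodinane, pyridine, CH2Cl2, 0 °C → rt
Reagents that add atoms: none
Why: Buffered Dess–Martin oxidation of the benzylic alcohol should give the β-ketoester without touching the acetals or the chromene double bond.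

**Step 10**
Reactants: 14 allyl 3-[2-fluoro-4,6-bis(methoxymethoxy)phenyl]-2-[5-(methoxymethoxy)-2,2-dimethyl-2H-chromen-8-yl]-3-oxopropanoate
Product: 16 allyl 5,7-bis(methoxymethoxy)-3-[5-(methoxymethoxy)-2,2-dimethyl-2H-chromen-8-yl]-4-oxochromane-3-carboxylate (racemic), via hydroxymethyl adduct 15 (not isolated)
Conditions: (CH2O)n (3 equiv), Cs2CO3 (1.5 equiv), DMF, rt 1 h, then 60 °C
Reagents that add atoms: formaldehyde (from paraformaldehyde) C=O
Why: Proposed new method: Cs2CO3 removes C3–H of 14 (acidified by the C4 ketone, the ester and ring B), the enolate adds through carbon to monomeric formaldehyde, and the primary alkoxide 15 attacks the fluorine-bearing ring-A carbon ortho to the C4 ketone to give a Meisenheimer complex, stabilised by that carbonyl, which expels fluoride. The closest known reaction types are the hydroxymethylation of α-substituted β-ketoesters with formaldehyde and the alkoxide or phenoxide ring closure of ortho-fluoroaryl ketones to chromanones and xanthones, also run in domino form on nitro-activated fluoroarenes; their merger on a fluoroarene activated by the ketone alone and carrying two alkoxy groups is the new element. Ring C closes as a six-membered ring by ipso attack of oxygen on the trigonal C–F carbon (addition–elimination, formally 6-exo-trig counted on the C8a=C8 bond). The new quaternary stereocentre C3 forms racemic and needs no control, because step 11 turns it into a planar enolate. The step needs C- rather than O-hydroxymethylation, and alkoxide substitution rather than O-arylation by the ester-enolate oxygen (which would give a 2-allyloxyisoflavone) or retro-Claisen cleavage; running the aldol to completion at room temperature before warming leaves little free enolate, 15 has no α-hydrogen and so cannot dehydrate, retro-aldol only returns 14, and the alkoxide is a far better nucleophile than the delocalised enolate. Both alkoxy groups of ring A are meta to the C–F carbon and so do not oppose the substitution.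

**Step 11**
Reactants: 16 allyl 5,7-bis(methoxymethoxy)-3-[5-(methoxymethoxy)-2,2-dimethyl-2H-chromen-8-yl]-4-oxochromane-3-carboxylate
Product: 17 (3R)-5,7-bis(methoxymethoxy)-3-[5-(methoxymethoxy)-2,2-dimethyl-2H-chromen-8-yl]chroman-4-one
Conditions: Pd2(dba)3 (5 mol %), (S)-(CF3)3-t-BuPHOX (12.5 mol %), Meldrum's acid (2.5 equiv), 1,4-dioxane, 40 °C
Reagents that add atoms: none
Why: Palladium-catalysed decarboxylative asymmetric protonation (zerovalent palladium ionises the allyl ester, CO2 is lost, and the ligand-bound palladium enolate is protonated on one face by Meldrum's acid) is established for 3-aryl chromanone allyl esters and should set C3 as R under ligand control in a medium that stays acidic.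

**Step 12**
Reactants: 17 (3R)-5,7-bis(methoxymethoxy)-3-[5-(methoxymethoxy)-2,2-dimethyl-2H-chromen-8-yl]chroman-4-one
Product: 18 (3R)-5,7-dihydroxy-3-(5-hydroxy-2,2-dimethyl-2H-chromen-8-yl)chroman-4-one (target)
Conditions: HCl (1.25 M in MeOH), THF, 0 °C → rt; pH 6 phosphate buffer work-up
Reagents that add atoms: none
Why: Acid-catalysed acetal methanolysis should remove the three MOM groups under the acidic, non-basic regime in which the C3–H centre of isoflavanones is least prone to enolisation, and which 2,2-dimethylchromenes normally tolerate.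

**Compound list**
1 | 5-fluororesorcinol | Oc1cc(O)cc(F)c1 | starting material
2 | [(2-fluoro-4,6-dihydroxyphenyl)methylidene]dimethyliminium dichlorophosphate | C[N+](C)=Cc1c(F)cc(O)cc1O.[O-]P(Cl)(Cl)=O | intermediate
3 | 2-fluoro-4,6-dihydroxybenzaldehyde | O=Cc1c(F)cc(O)cc1O | intermediate
4 | 2-fluoro-4,6-bis(methoxymethoxy)benzaldehyde | COCOc1cc(F)c(C=O)c(OCOC)c1 | intermediate
5 | 2,4-dihydroxyphenylacetic acid | OC(=O)Cc1ccc(O)cc1O | starting material
6 | 6-hydroxybenzofuran-2(3H)-one | O=C1Cc2ccc(O)cc2O1 | intermediate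
7 | 6-(methoxymethoxy)benzofuran-2(3H)-one | COCOc1ccc2CC(=O)Oc2c1 | intermediate
8 | allyl 2-[2-hydroxy-4-(methoxymethoxy)phenyl]acetate | C=CCOC(=O)Cc1ccc(OCOC)cc1O | intermediate
9 | allyl 2-[4-(methoxymethoxy)-2-[(2-methylbut-3-yn-2-yl)oxy]phenyl]acetate | C=CCOC(=O)Cc1ccc(OCOC)cc1OC(C)(C)C#C | intermediate
10 | allyl 2-[2-hydroxy-4-(methoxymethoxy)-3-(3-methylbuta-1,2-dien-1-yl)phenyl]acetate | C=CCOC(=O)Cc1ccc(OCOC)c(C=C=C(C)C)c1O | intermediate
11 | allyl 2-[5-(methoxymethoxy)-2,2-dimethyl-2H-chromen-8-yl]acetate | C=CCOC(=O)Cc1ccc(OCOC)c2C=CC(C)(C)Oc12 | intermediate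
12 | lithium enolate of 11 (double-bond geometry not defined) | C=CCOC(O[Li])=Cc1ccc(OCOC)c2C=CC(C)(C)Oc12 | intermediate
13 | allyl 3-[2-fluoro-4,6-bis(methoxymethoxy)phenyl]-3-hydroxy-2-[5-(methoxymethoxy)-2,2-dimethyl-2H-chromen-8-yl]propanoate (diastereomer mixture, racemic) | C=CCOC(=O)C(c1ccc(OCOC)c2C=CC(C)(C)Oc12)C(O)c1c(F)cc(OCOC)cc1OCOC | intermediate
14 | allyl 3-[2-fluoro-4,6-bis(methoxymethoxy)phenyl]-2-[5-(methoxymethoxy)-2,2-dimethyl-2H-chromen-8-yl]-3-oxopropanoate (racemic) | C=CCOC(=O)C(c1ccc(OCOC)c2C=CC(C)(C)Oc12)C(=O)c1c(F)cc(OCOC)cc1OCOC | intermediate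
15 | allyl 3-[2-fluoro-4,6-bis(methoxymethoxy)phenyl]-2-(hydroxymethyl)-2-[5-(methoxymethoxy)-2,2-dimethyl-2H-chromen-8-yl]-3-oxopropanoate (racemic, present as its alkoxide) | C=CCOC(=O)C(CO)(c1ccc(OCOC)c2C=CC(C)(C)Oc12)C(=O)c1c(F)cc(OCOC)cc1OCOC | intermediate
16 | allyl 5,7-bis(methoxymethoxy)-3-[5-(methoxymethoxy)-2,2-dimethyl-2H-chromen-8-yl]-4-oxochromane-3-carboxylate (racemic) | C=CCOC(=O)C1(c2ccc(OCOC)c3C=CC(C)(C)Oc23)COc2cc(OCOC)cc(OCOC)c2C1=O | intermediate
17 | (3R)-5,7-bis(methoxymethoxy)-3-[5-(methoxymethoxy)-2,2-dimethyl-2H-chromen-8-yl]chroman-4-one | CC1(C)C=Cc2c(OCOC)ccc([C@@H]3COc4cc(OCOC)cc(OCOC)c4C3=O)c2O1 | intermediate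
18 | (3R)-5,7-dihydroxy-3-(5-hydroxy-2,2-dimethyl-2H-chromen-8-yl)chroman-4-one | CC1(C)C=Cc2c(O)ccc([C@@H]3COc4cc(O)cc(O)c4C3=O)c2O1 | target

**Count**
Total steps: 12. Longest linear sequence: 10 (steps 3–7, then 8–12).

**Steps most likely to fail**

Step 10. The alkoxide may revert by retro-aldol faster than it displaces fluoride from the electron-rich ring A, so that the enolate of 14 is lost to O-arylation through its ester oxygen or to retro-Claisen cleavage. The fallback uses known chemistry with the ring-A oxygen in place from the start; it sets out from 11 and comes back at 16. Compound 11 is α-methylenated (paraformaldehyde, K2CO3, Bu4NI, DMF) to allyl 2-[5-(methoxymethoxy)-2,2-dimethyl-2H-chromen-8-yl]prop-2-enoate F1. Commercial 2,4,6-trihydroxybenzaldehyde is treated with MOMCl (2 equiv) and iPr2NEt to give 2-hydroxy-4,6-bis(methoxymethoxy)benzaldehyde F2, the chelated hydroxyl staying free. F2 and F1 are joined with K2CO3 in DMF by a domino oxa-Michael/aldol reaction (phenoxide onto the acrylate CH2, then the ester enolate onto the aldehyde). This should give allyl 4-hydroxy-5,7-bis(methoxymethoxy)-3-[5-(methoxymethoxy)-2,2-dimethyl-2H-chromen-8-yl]chromane-3-carboxylate F3, which cannot dehydrate because C3 is quaternary. Dess–Martin oxidation of F3 gives 16.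

Step 11. Facial discrimination in the protonation of the palladium enolate may be poor (only one ortho substituent on ring B, a peri alkoxy group at C5), or an adventitious achiral acid may protonate it. The fallback sets out from 16 and comes back at 17. Compound 16 is deallylated and decarboxylated without stereocontrol (Pd(PPh3)4, morpholine, THF) to racemic 5,7-bis(methoxymethoxy)-3-[5-(methoxymethoxy)-2,2-dimethyl-2H-chromen-8-yl]chroman-4-one F4. Asymmetric transfer hydrogenation under dynamic kinetic resolution (RuCl[(R,R)-TsDPEN](p-cymene), HCO2H/Et3N, the amine equilibrating C3 of the unreacted ketone) should give the cis alcohol (3R,4R)-5,7-bis(methoxymethoxy)-3-[5-(methoxymethoxy)-2,2-dimethyl-2H-chromen-8-yl]chroman-4-ol F5. Base-free Dess–Martin oxidation of F5 returns the ketone 17 with C3 untouched.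

Step 12. Configurational integrity at C3 may be lost through acid-catalysed enolisation while the slower 7- and 4'-acetals are cleaved. The fallback exchanges the protecting groups before the stereocentre exists; it sets out from 16 and comes back at 18. Acid methanolysis of 16 (HCl, MeOH, C3 still quaternary) gives allyl 5,7-dihydroxy-3-(5-hydroxy-2,2-dimethyl-2H-chromen-8-yl)-4-oxochromane-3-carboxylate F6. Silylation (TBSOTf, 2,6-lutidine, CH2Cl2) gives allyl 5,7-bis(tert-butyldimethylsilyloxy)-3-[5-(tert-butyldimethylsilyloxy)-2,2-dimethyl-2H-chromen-8-yl]-4-oxochromane-3-carboxylate F7. The decarboxylative protonation of step 11 then gives (3R)-5,7-bis(tert-butyldimethylsilyloxy)-3-[5-(tert-butyldimethylsilyloxy)-2,2-dimethyl-2H-chromen-8-yl]chroman-4-one F8. Et3N·3HF in THF at 0 °C, a weakly acidic fluoride source, releases 18.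

**Further compounds**
F1 | step 10 | allyl 2-[5-(methoxymethoxy)-2,2-dimethyl-2H-chromen-8-yl]prop-2-enoate | C=CCOC(=O)C(=C)c1ccc(OCOC)c2C=CC(C)(C)Oc12
F2 | step 10 | 2-hydroxy-4,6-bis(methoxymethoxy)benzaldehyde | COCOc1cc(O)c(C=O)c(OCOC)c1
F3 | step 10 | allyl 4-hydroxy-5,7-bis(methoxymethoxy)-3-[5-(methoxymethoxy)-2,2-dimethyl-2H-chromen-8-yl]chromane-3-carboxylate (diastereomer mixture, racemic) | C=CCOC(=O)C1(c2ccc(OCOC)c3C=CC(C)(C)Oc23)COc2cc(OCOC)cc(OCOC)c2C1O
F4 | step 11 | racemic 5,7-bis(methoxymethoxy)-3-[5-(methoxymethoxy)-2,2-dimethyl-2H-chromen-8-yl]chroman-4-one | CC1(C)C=Cc2c(OCOC)ccc(C3COc4cc(OCOC)cc(OCOC)c4C3=O)c2O1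
F5 | step 11 | (3R,4R)-5,7-bis(methoxymethoxy)-3-[5-(methoxymethoxy)-2,2-dimethyl-2H-chromen-8-yl]chroman-4-ol (aryl and hydroxyl cis) | CC1(C)C=Cc2c(OCOC)ccc([C@@H]3COc4cc(OCOC)cc(OCOC)c4[C@@H]3O)c2O1
F6 | step 12 | allyl 5,7-dihydroxy-3-(5-hydroxy-2,2-dimethyl-2H-chromen-8-yl)-4-oxochromane-3-carboxylate (racemic) | C=CCOC(=O)C1(c2ccc(O)c3C=CC(C)(C)Oc23)COc2cc(O)cc(O)c2C1=O
F7 | step 12 | allyl 5,7-bis(tert-butyldimethylsilyloxy)-3-[5-(tert-butyldimethylsilyloxy)-2,2-dimethyl-2H-chromen-8-yl]-4-oxochromane-3-carboxylate (racemic) | C=CCOC(=O)C1(c2ccc(O[Si](C)(C)C(C)(C)C)c3C=CC(C)(C)Oc23)COc2cc(O[Si](C)(C)C(C)(C)C)cc(O[Si](C)(C)C(C)(C)C)c2C1=O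
F8 | step 12 | (3R)-5,7-bis(tert-butyldimethylsilyloxy)-3-[5-(tert-butyldimethylsilyloxy)-2,2-dimethyl-2H-chromen-8-yl]chroman-4-one | CC1(C)C=Cc2c(O[Si](C)(C)C(C)(C)C)ccc([C@@H]3COc4cc(O[Si](C)(C)C(C)(C)C)cc(O[Si](C)(C)C(C)(C)C)c4C3=O)c2O1
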